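**Retrosynthetic overview**

1. The target is a bridged acetal (6,12-epoxy-dibenzo[b,f]oxocine, a 2,8-dioxabicyclo[3.3.1]nonane). Ring A (the benzaldehyde ring) carries on two adjacent carbons the acetal carbon C-a and the acetyl-bearing carbon C-c. C-a is bonded to the ring-B aryl ether oxygen and to the bridge oxygen; C-c is bonded to C-b, the oxygenated benzylic carbon on ring B.
2. Enabling feature: C-a is a donor carbon (two O) and C-c an acceptor carbon (alpha to C=O) on ortho positions of ring A, with OMe next to the ring carbon that bears C-a. Excising these two ring-A carbons as an aryne rejoins C-a and C-c as the push-pull C2=C3 bond of a (4S)-3-acetyl-4H-chromen-4-ol silyl ether whose C4-O is the future bridge oxygen. One aryne insertion with transannular acetalisation therefore gives both aryl bonds, the eight-membered ring and the acetal bridge.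
3. The pyridine ring is made last. Ring B is carried as a second, slower-firing ortho-silylaryl triflate; its aryne takes up the enolate of 3-oxobutanal and ammonia closes the 3-methylisoquinoline, so no azine nitrogen meets the first aryne.
4. Both aryne precursors come from one bromophenol made from 2,4,6-trihydroxybenzaldehyde. The only catalyst-set stereocentre is C4 of the chromenol; C-a is relayed by the bridge geometry and C-c is set by convex-face protonation.
5. Ring order: benzene rings A and B (one bought arene) → pyran ring of the chromene → key step (cyclobutene → eight-membered ring → bicyclic acetal) → pyridine ring.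

Key step: step 12

Assumption: sodium (E)-3-oxobut-1-en-1-olate (22) is taken as a commercial salt (otherwise one step from acetone, ethyl formate and NaOMe).
Remark: the acetyl-bearing carbon is enolisable and equilibration is not assumed to favour the target epimer (acetyl cis to the ring-B bridge carbon), so it is fixed by kinetic protonation in step 14 and only mild acid follows.

**Route**

Step 1
Reactants: 1 2,4,6-trihydroxybenzaldehyde
Product: 2 4-formyl-3,5-dihydroxyphenyl 2,2-dimethylpropanoate
Conditions: PivCl (1.0 equiv), Et3N, THF, −40 °C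
Reagents that add atoms: pivaloyl chloride CC(C)(C)C(=O)Cl
Why: Selective O-acylation, since the 4-OH is the most acidic hydroxyl and the only one not held in an O–H···O=C hydrogen bond.

Step 2
Reactants: 2 4-formyl-3,5-dihydroxyphenyl 2,2-dimethylpropanoate
Product: 3 4-formyl-3-hydroxy-5-(methoxymethoxy)phenyl 2,2-dimethylpropanoate
Conditions: MOMCl (1.05 equiv), i-Pr2NEt, CH2Cl2, 0 °C
Reagents that add atoms: chloromethyl methyl ether COCCl
Why: Williamson-type O-alkylation should stop after one of the two equivalent ortho hydroxyls, because the remaining one is then fully chelated to the aldehyde.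

Step 3
Reactants: 3 4-formyl-3-hydroxy-5-(methoxymethoxy)phenyl 2,2-dimethylpropanoate
Product: 4 2-bromo-4-formyl-3-hydroxy-5-(methoxymethoxy)phenyl 2,2-dimethylpropanoate
Conditions: NBS, CH2Cl2, −20 °C
Reagents that add atoms: N-bromosuccinimide O=C1CCC(=O)N1Br
Why: Electrophilic aromatic bromination should go ortho to the free, chelated phenol, the only other ring position being flanked by the pivalate and the MOM ether.

Step 4
Reactants: 4 2-bromo-4-formyl-3-hydroxy-5-(methoxymethoxy)phenyl 2,2-dimethylpropanoate
Product: 5 2-bromo-4-formyl-3-methoxy-5-(methoxymethoxy)phenyl 2,2-dimethylpropanoate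
Conditions: MeI, K2CO3, DMF, 23 °C
Reagents that add atoms: iodomethane CI
Why: Williamson methylation of the phenol that directed the bromination puts the future ring methoxy group next to the bromine-bearing carbon, with the aryl pivalate stable to dry carbonate.

Step 5
Reactants: 5 2-bromo-4-formyl-3-methoxy-5-(methoxymethoxy)phenyl 2,2-dimethylpropanoate
Product: 7 2-bromo-4-(dimethoxymethyl)-3-methoxy-5-(methoxymethoxy)phenol, via acetal pivalate 6 (not isolated)
Conditions: HC(OMe)3, pyridinium p-toluenesulfonate (cat.), MeOH, 50 °C; then n-BuNH2, 40 °C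
Reagents that add atoms: trimethyl orthoformate COC(OC)OC
Why: Acetalisation masks the aldehyde against butyllithium, and aminolysis of the activated aryl ester then frees the phenol under non-acidic conditions that leave acetal and MOM ether intact.

Step 6
Reactants: 7 2-bromo-4-(dimethoxymethyl)-3-methoxy-5-(methoxymethoxy)phenol
Product: 10 4-(dimethoxymethyl)-3-methoxy-5-(methoxymethoxy)-2-(trimethylsilyl)phenyl trifluoromethanesulfonate, via aryl trimethylsilyl ether 8 (not isolated), via lithium 2-silylphenolate 9 (not isolated)
Conditions: HN(SiMe3)2, THF, 65 °C, concentrate; n-BuLi, THF, −78 to 23 °C; Tf2O, −78 °C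
Reagents that add atoms: hexamethyldisilazane C[Si](C)(C)N[Si](C)(C)C; trifluoromethanesulfonic anhydride O=S(=O)(OS(=O)(=O)C(F)(F)F)C(F)(F)F
Why: O-silylation, bromine–lithium exchange with 1,3-O-to-C silyl shift (retro-Brook rearrangement) and triflation of the phenolate is the standard one-pot access to ortho-silylaryl triflates.

Step 7
Reactants: 7 2-bromo-4-(dimethoxymethyl)-3-methoxy-5-(methoxymethoxy)phenol
Product: 11 [2-bromo-4-(dimethoxymethyl)-3-methoxy-5-(methoxymethoxy)phenoxy](tert-butyl)dimethylsilane
Conditions: TBSCl, imidazole, DMF, 23 °C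
Reagents that add atoms: tert-butyldimethylsilyl chloride CC(C)(C)[Si](C)(C)Cl
Why: Routine phenol silylation installs the bulkier silyl group that is to migrate to carbon in the next step.

Step 8
Reactants: 11 [2-bromo-4-(dimethoxymethyl)-3-methoxy-5-(methoxymethoxy)phenoxy](tert-butyl)dimethylsilane
Product: 13 2-[tert-butyl(dimethyl)silyl]-4-(dimethoxymethyl)-3-methoxy-5-(methoxymethoxy)phenyl trifluoromethanesulfonate, via lithium 2-silylphenolate 12 (not isolated)
Conditions: n-BuLi, THF, −78 to 0 °C; Tf2O, −78 °C
Reagents that add atoms: trifluoromethanesulfonic anhydride O=S(=O)(OS(=O)(=O)C(F)(F)F)C(F)(F)F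
Why: The same bromine–lithium exchange, retro-Brook shift and triflation should give a silyl triflate whose hindered silicon is attacked by fluoride far more slowly than trimethylsilyl, so that it stays latent in step 12.

Step 9
Reactants: 13 2-[tert-butyl(dimethyl)silyl]-4-(dimethoxymethyl)-3-methoxy-5-(methoxymethoxy)phenyl trifluoromethanesulfonate
Product: 14 2-[tert-butyl(dimethyl)silyl]-4-formyl-5-hydroxy-3-methoxyphenyl trifluoromethanesulfonate
Conditions: 1 M HCl, THF–MeOH, 0 to 23 °C
Reagents that add atoms: water O
Why: Mild acid hydrolyses the electron-rich dimethyl acetal and then the MOM ether ortho to the new carbonyl, while the silyl group, flanked by the electron-withdrawing triflate, should resist protodesilylation.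

Step 10
Reactants: 14 2-[tert-butyl(dimethyl)silyl]-4-formyl-5-hydroxy-3-methoxyphenyl trifluoromethanesulfonate; 15 but-3-yn-2-one
Product: 16 (4S)-3-acetyl-6-[tert-butyl(dimethyl)silyl]-4-hydroxy-5-methoxy-4H-chromen-7-yl trifluoromethanesulfonate
Conditions: β-isocupreidine or α-isocupreine (C19H22N2O2, 10 mol %; the pseudoenantiomer that gives the 4S sense), THF, −20 °C
Reagents that add atoms: none
Why: Domino oxa-Michael/intramolecular Morita–Baylis–Hillman-type aldol in which the phenoxide takes the ynone beta-carbon and the amine-bound enolate closes onto the aldehyde, the chiral ammonium enolate choosing the aldehyde face and so setting the 4S carbinol, the only catalyst-set centre.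

Step 11
Reactants: 16 (4S)-3-acetyl-6-[tert-butyl(dimethyl)silyl]-4-hydroxy-5-methoxy-4H-chromen-7-yl trifluoromethanesulfonate
Product: 17 (4S)-3-acetyl-6-[tert-butyl(dimethyl)silyl]-4-{[tert-butyl(dimethyl)silyl]oxy}-5-methoxy-4H-chromen-7-yl trifluoromethanesulfonate
Conditions: TBSCl, imidazole, 4-(dimethylamino)pyridine (cat.), DMF, 23 °C
Reagents that add atoms: tert-butyldimethylsilyl chloride CC(C)(C)[Si](C)(C)Cl
Why: Silylation under base keeps the ionisable 4H-chromen-4-ol away from acid, masks the hydroxyl against aryne O-arylation and leaves its oxygen as the internal nucleophile for step 12.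

Step 12
Reactants: 10 4-(dimethoxymethyl)-3-methoxy-5-(methoxymethoxy)-2-(trimethylsilyl)phenyl trifluoromethanesulfonate; 17 (4S)-3-acetyl-6-[tert-butyl(dimethyl)silyl]-4-{[tert-butyl(dimethyl)silyl]oxy}-5-methoxy-4H-chromen-7-yl trifluoromethanesulfonate
Product: 21 ring-B silyl triflate bridged acetal (R,R,S), via aryne 18 (not isolated), via benzocyclobutene adduct 19 (not isolated), via cesium enolate 20 (not isolated)
Conditions: 10 (1.3 equiv), CsF (3 equiv), MeCN, 0 to 23 °C; AcOH quench at −20 °C
Reagents that add atoms: none
Why: Proposed new method: fluoride should unmask aryne 18 from the trimethylsilyl triflate 10 only (the tert-butyldimethylsilyl triflate in 17 stays closed to CsF at room temperature), the enol-ether carbon C3 of 17 attacks the aryne carbon remote from OMe, and collapse of the aryl anion/oxocarbenium pair closes the four-membered ring of the cis-fused adduct 19 as a stepwise [2+2], the closest known reactions being aryne [2+2] additions to enol ethers and enamides and the formal C=C insertion of arynes into vinylogous amides. The donor–acceptor cyclobutene should then open by retro-aldol-type heterolysis of the former C2–C3 bond (cation held by the aryloxy oxygen and the ortho-methoxy/para-alkoxy ring A, anion as the ketone enolate), as in aryne acyl-alkylation, which expands the pyran to an eight-membered ring. The silyl ether oxygen on the 4S carbon captures the oxocarbenium across that ring (6-exo-trig for the isochroman ring, closing both six-membered rings of the bicycle at once) and fluoride removes the silyl group. The acetal carbon can only form in the configuration that lets the one-oxygen bridge span the ring, so it is relayed from the catalyst-set carbinol, and the acetyl-bearing carbon is set on quench by protonation of enolate 20 on the convex face, anti to the aryl bridge on the neighbouring carbon. The step needs chemoselectivity for a weakly nucleophilic push-pull alkene, which is why 17 carries no azine nitrogen, free hydroxyl or other aryne trap, and aryne regioselectivity, which the methoxy group next to the anion-bearing carbon secures. Beta-elimination of the new bridge oxygen from 20 is disfavoured because that C–O bond is a ring bond nearly orthogonal to the enolate pi system.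

Step 13
Reactants: 21 ring-B silyl triflate bridged acetal (R,R,S); 22 sodium (E)-3-oxobut-1-en-1-olate
Product: 25 protected target as epimer mixture at the acetyl-bearing carbon, via ring-B aryne 23 (not isolated), via keto aldehyde 24 (not isolated)
Conditions: 22 (3 equiv), Bu4NF, THF–MeCN, 60 °C; then 28% aq. NH3, 60 °C
Reagents that add atoms: ammonia N
Why: Aryne acyl-alkylation/condensation: the stronger fluoride source opens the hindered silyl triflate to aryne 23, the enolate adds through carbon to the aryne carbon remote from OMe, the aryl anion attacks the formyl group (more electrophilic than acetyl) and the four-membered alkoxide fragments to keto aldehyde 24, which ammonia closes to the 3-methylisoquinoline, the basic medium being expected to scramble the acetyl-bearing centre only.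

Step 14
Reactants: 25 protected target as epimer mixture at the acetyl-bearing carbon
Product: 27 protected target (R,R,S), via potassium enolate 26 (not isolated)
Conditions: KN(SiMe3)2 (1.05 equiv), THF, −78 to −40 °C; AcOH, −78 °C
Reagents that add atoms: none
Why: Equilibrating deprotonation gives the ring-A-conjugated enolate (the benzylic methine is far more acidic than the acetyl methyl), and kinetic protonation should occur on the convex face, anti to the axial aryl bridge on the adjacent carbon, placing acetyl cis to that bridge as in the target.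

Step 15
Reactants: 27 protected target (R,R,S)
Product: 28 CNP0584953.1
Conditions: 0.5 M HCl, THF–H2O, 0 °C, short reaction time
Reagents that add atoms: water O
Why: Acid hydrolysis of the electron-rich aryl dimethyl acetal and of the MOM ether ortho to the liberated aldehyde, with the bridged acetal kept closed by its bicyclic stability and the protonated isoquinoline disfavouring ionisation at the benzylic C–O bond, and with low temperature limiting acid-catalysed enolisation of the ketone.

**Compound list**

1 | 2,4,6-trihydroxybenzaldehyde | O=Cc1c(O)cc(O)cc1O | starting material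
2 | 4-formyl-3,5-dihydroxyphenyl 2,2-dimethylpropanoate | O=Cc1c(O)cc(OC(=O)C(C)(C)C)cc1O | intermediate
3 | 4-formyl-3-hydroxy-5-(methoxymethoxy)phenyl 2,2-dimethylpropanoate | O=Cc1c(O)cc(OC(=O)C(C)(C)C)cc1OCOC | intermediate
4 | 2-bromo-4-formyl-3-hydroxy-5-(methoxymethoxy)phenyl 2,2-dimethylpropanoate | O=Cc1c(O)c(Br)c(OC(=O)C(C)(C)C)cc1OCOC | intermediate
5 | 2-bromo-4-formyl-3-methoxy-5-(methoxymethoxy)phenyl 2,2-dimethylpropanoate | O=Cc1c(OC)c(Br)c(OC(=O)C(C)(C)C)cc1OCOC | intermediate
6 | 2-bromo-4-(dimethoxymethyl)-3-methoxy-5-(methoxymethoxy)phenyl 2,2-dimethylpropanoate (acetal pivalate, not isolated) | COC(OC)c1c(OC)c(Br)c(OC(=O)C(C)(C)C)cc1OCOC | intermediate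
7 | 2-bromo-4-(dimethoxymethyl)-3-methoxy-5-(methoxymethoxy)phenol | COC(OC)c1c(OC)c(Br)c(O)cc1OCOC | intermediate
8 | [2-bromo-4-(dimethoxymethyl)-3-methoxy-5-(methoxymethoxy)phenoxy]trimethylsilane (not isolated) | COC(OC)c1c(OC)c(Br)c(O[Si](C)(C)C)cc1OCOC | intermediate
9 | lithium 4-(dimethoxymethyl)-3-methoxy-5-(methoxymethoxy)-2-(trimethylsilyl)phenolate (not isolated) | COC(OC)c1c(OC)c([Si](C)(C)C)c([O-])cc1OCOC.[Li+] | intermediate
10 | 4-(dimethoxymethyl)-3-methoxy-5-(methoxymethoxy)-2-(trimethylsilyl)phenyl trifluoromethanesulfonate | COC(OC)c1c(OC)c([Si](C)(C)C)c(OS(=O)(=O)C(F)(F)F)cc1OCOC | intermediate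
11 | [2-bromo-4-(dimethoxymethyl)-3-methoxy-5-(methoxymethoxy)phenoxy](tert-butyl)dimethylsilane | COC(OC)c1c(OC)c(Br)c(O[Si](C)(C)C(C)(C)C)cc1OCOC | intermediate
12 | lithium 2-[tert-butyl(dimethyl)silyl]-4-(dimethoxymethyl)-3-methoxy-5-(methoxymethoxy)phenolate (not isolated) | COC(OC)c1c(OC)c([Si](C)(C)C(C)(C)C)c([O-])cc1OCOC.[Li+] | intermediate
13 | 2-[tert-butyl(dimethyl)silyl]-4-(dimethoxymethyl)-3-methoxy-5-(methoxymethoxy)phenyl trifluoromethanesulfonate | COC(OC)c1c(OC)c([Si](C)(C)C(C)(C)C)c(OS(=O)(=O)C(F)(F)F)cc1OCOC | intermediate
14 | 2-[tert-butyl(dimethyl)silyl]-4-formyl-5-hydroxy-3-methoxyphenyl trifluoromethanesulfonate | O=Cc1c(OC)c([Si](C)(C)C(C)(C)C)c(OS(=O)(=O)C(F)(F)F)cc1O | intermediate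
15 | but-3-yn-2-one | CC(=O)C#C | starting material
16 | (4S)-3-acetyl-6-[tert-butyl(dimethyl)silyl]-4-hydroxy-5-methoxy-4H-chromen-7-yl trifluoromethanesulfonate | CC(=O)C1=COc2cc(OS(=O)(=O)C(F)(F)F)c([Si](C)(C)C(C)(C)C)c(OC)c2[C@@H]1O | intermediate
17 | (4S)-3-acetyl-6-[tert-butyl(dimethyl)silyl]-4-{[tert-butyl(dimethyl)silyl]oxy}-5-methoxy-4H-chromen-7-yl trifluoromethanesulfonate | CC(=O)C1=COc2cc(OS(=O)(=O)C(F)(F)F)c([Si](C)(C)C(C)(C)C)c(OC)c2[C@@H]1O[Si](C)(C)C(C)(C)C | intermediate
18 | 4-(dimethoxymethyl)-3-methoxy-5-(methoxymethoxy)benzyne (aryne carbons 1 and 2; not isolated) | COC(OC)C1=C(OC)C#CC=C1OCOC | intermediate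
19 | benzocyclobutene adduct: ring A fused through its two aryne carbons to C2 (H, aryloxy O) and C3 (acetyl) of the 4-silyloxychroman, cis ring fusion, anti to the silyloxy group (not isolated) | COc1c(C(OC)OC)c(OCOC)cc2c1[C@H]1Oc3cc(OS(=O)(=O)C(F)(F)F)c([Si](C)(C)C(C)(C)C)c(OC)c3[C@H](O[Si](C)(C)C(C)(C)C)[C@]12C(C)=O | intermediate
20 | cesium enolate of 21 (acetyl-bearing carbon sp2, enolate geometry not defined; other two centres as in 21; not isolated) | COc1c(C(OC)OC)c(OCOC)cc2c1[C@H]1Oc3cc(OS(=O)(=O)C(F)(F)F)c([Si](C)(C)C(C)(C)C)c(OC)c3[C@H](O1)C2=C(C)[O-].[Cs+] | intermediate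
21 | bridged acetal with 11-acetyl-6,12-epoxy-6H,12H-dibenzo[b,f]oxocine core; ring A: OMe, CH(OMe)2, OMOM; ring B: OMe, Si(t-Bu)Me2, OTf; acetal carbon R, oxygenated benzylic carbon R, acetyl-bearing carbon S | COc1c(C(OC)OC)c(OCOC)cc2c1[C@H]1Oc3cc(OS(=O)(=O)C(F)(F)F)c([Si](C)(C)C(C)(C)C)c(OC)c3[C@H](O1)[C@H]2C(C)=O | intermediate
22 | sodium (E)-3-oxobut-1-en-1-olate | CC(=O)/C=C/[O-].[Na+] | starting material
23 | ring-B aryne from 21 (didehydro at the carbons that carried Si and OTf; not isolated) | COc1c(C(OC)OC)c(OCOC)cc2c1[C@H]1OC3=CC#CC(OC)=C3[C@H](O1)[C@H]2C(C)=O | intermediate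
24 | keto aldehyde: ring B carries CHO (next to OMe) and CH2C(O)CH3; acetyl-bearing carbon as epimer mixture; other centres R,R (not isolated) | COc1c(C(OC)OC)c(OCOC)cc2c1[C@H]1Oc3cc(CC(C)=O)c(C=O)c(OC)c3[C@H](O1)C2C(C)=O | intermediate
25 | target protected as dimethyl acetal and MOM ether, epimer mixture at the acetyl-bearing carbon; other centres R,R | COc1c(C(OC)OC)c(OCOC)cc2c1[C@H]1Oc3cc4cc(C)ncc4c(OC)c3[C@H](O1)C2C(C)=O | intermediate
26 | potassium enolate of 25 (enolate geometry not defined; not isolated) | COc1c(C(OC)OC)c(OCOC)cc2c1[C@H]1Oc3cc4cc(C)ncc4c(OC)c3[C@H](O1)C2=C(C)[O-].[K+] | intermediate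
27 | target protected as dimethyl acetal and MOM ether; acetal carbon R, oxygenated benzylic carbon R, acetyl-bearing carbon S | COc1c(C(OC)OC)c(OCOC)cc2c1[C@H]1Oc3cc4cc(C)ncc4c(OC)c3[C@H](O1)[C@H]2C(C)=O | intermediate
28 | CNP0584953.1; acetal carbon R, oxygenated benzylic carbon R, acetyl-bearing carbon S | COc1c(C=O)c(O)cc2c1[C@H]1Oc3cc4cc(C)ncc4c(OC)c3[C@H](O1)[C@H]2C(C)=O | target

**Step count and risks**

Total step count: 15. Longest linear sequence: 14 steps (steps 1–5 and 7–15); step 6 is a one-step branch that joins at step 12.

Step 12 (riskiest; Proposed new method). What may go wrong: the push-pull enol ether may be too weak a nucleophile, so that aryne self-reaction or attack by the acetyl oxygen wins, or the cyclobutene may fail to fragment. The fallback uses the documented [2+2]/ring-opening of arynes with vinylogous amides on an open-chain substrate and closes the acetal separately. It sets out from 17: pyrrolidine (THF, 23 °C) should open the vinylogous ester by addition–elimination to the vinylogous amide F1 with release of the ring-B phenol. TBSCl/imidazole would give the bis-silyl ether F2. Aryne 18, generated from 10 with CsF in MeCN, should insert into the enaminone C=C bond of F2, and aqueous work-up would hydrolyse the iminium to keto aldehyde F3. HF·pyridine in THF would remove both O-silyl groups, and pyridinium p-toluenesulfonate with 4 Å molecular sieves in CH2Cl2 should close the hydroxy aldehyde to 21. The fallback comes back at 21, as an epimer mixture at the acetyl-bearing carbon that step 14 resets.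

Step 13. What may go wrong: migration of the acetyl instead of the formyl group, O-arylation of the ambident enolate, or sluggish fluoride attack at the hindered silicon with competing loss of the triflate. The fallback sets out from 21: aryne 23 is generated with Bu4NF in the presence of (E)-4-(dimethylamino)but-3-en-2-one instead of 22. Formal insertion into the vinylogous amide C=C bond places the aminomethine carbon unambiguously next to OMe and should give the amino isochromene F4. NH4OAc and aqueous NH3 at 50 °C would convert F4 to 25, where the route is rejoined.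

Step 10. What may go wrong: poor facial selectivity in the amine-bound aldol, or erosion of enantiomeric purity by reversal of the cyclisation. The fallback sets out from 14: 1,4-diazabicyclo[2.2.2]octane (20 mol %, THF, 0 °C) and 15 should give the racemic chromenol F5. Acylative kinetic resolution with isobutyric anhydride, i-Pr2NEt and benzotetramisole (C15H12N2S; the enantiomer that acylates the 4R alcohol faster) would leave (4S)-16 and the (4R)-isobutyrate F6, which chromatography separates. The route is rejoined at 16.

Further compounds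
F1 | step 12 | 3-{(S)-[tert-butyl(dimethyl)silyl]oxy[3-(tert-butyldimethylsilyl)-6-hydroxy-2-methoxy-4-(triflyloxy)phenyl]methyl}-4-(pyrrolidin-1-yl)but-3-en-2-one (alkene geometry not defined) | CC(=O)C(=CN1CCCC1)[C@@H](O[Si](C)(C)C(C)(C)C)c1c(O)cc(OS(=O)(=O)C(F)(F)F)c([Si](C)(C)C(C)(C)C)c1OC
F2 | step 12 | O-tert-butyldimethylsilyl ether of F1 at the phenol | CC(=O)C(=CN1CCCC1)[C@@H](O[Si](C)(C)C(C)(C)C)c1c(O[Si](C)(C)C(C)(C)C)cc(OS(=O)(=O)C(F)(F)F)c([Si](C)(C)C(C)(C)C)c1OC
F3 | step 12 | open keto aldehyde: ring A with CHO and CH(COCH3)–CH(OSi)–aryl on adjacent carbons, both ring-B oxygens silylated, acetyl-bearing carbon as epimer mixture | COc1c(C(OC)OC)c(OCOC)cc(C(C(C)=O)[C@@H](O[Si](C)(C)C(C)(C)C)c2c(O[Si](C)(C)C(C)(C)C)cc(OS(=O)(=O)C(F)(F)F)c([Si](C)(C)C(C)(C)C)c2OC)c1C=O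
F4 | step 13 | amino isochromene: ring B fused to a 1-(dimethylamino)-3-methyl-1H-isochromene ring, aminal carbon and acetyl-bearing carbon undefined | COc1c(C(OC)OC)c(OCOC)cc2c1[C@H]1Oc3cc4C=C(C)OC(N(C)C)c4c(OC)c3[C@H](O1)C2C(C)=O
F5 | step 10 | racemic 3-acetyl-6-[tert-butyl(dimethyl)silyl]-4-hydroxy-5-methoxy-4H-chromen-7-yl trifluoromethanesulfonate | CC(=O)C1=COc2cc(OS(=O)(=O)C(F)(F)F)c([Si](C)(C)C(C)(C)C)c(OC)c2C1O
F6 | step 10 | (4R)-3-acetyl-6-[tert-butyl(dimethyl)silyl]-5-methoxy-7-(triflyloxy)-4H-chromen-4-yl 2-methylpropanoate | CC(=O)C1=COc2cc(OS(=O)(=O)C(F)(F)F)c([Si](C)(C)C(C)(C)C)c(OC)c2[C@H]1OC(=O)C(C)C
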